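Late readings show what a flask has finally made, so I began there, wanting the final side product in each flask below.

| flask | substrate | coupling partner | temperature | remark | time |
|---|---|---|---|---|---|
| epsilon | 0.50 mM | 0.65 mM | 15 °C | run made earlier |  |
| eta | 0.50 mM | 0.33 mM | 26 °C | run made earlier |  |
| delta | 0.50 mM | 1.3 mM | 15 °C | run made earlier |  |
| spring | 0.50 mM | 0.650 mM (fed, over 6.0 min) | 20 °C | all else is in the flask from the start; the feed brings no volume worth counting | 15 min |
| winter | 0.50 mM | 0.650 mM (in portions, 2, over 6.0 min) | 20 °C | first portion at the start, last at 6.0 min | 15 min |
| summer | 0.50 mM | 0.650 mM |  | everything together at the start at −10 °C, warmed to 20 °C at 6.0 min | 15 min |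
| dusk | 0.50 mM (fed, over 6.0 min) | 0.650 mM |  | the addition at −10 °C, then warmed to 20 °C; the feed brings no volume worth counting | 15 min |
| autumn | 0.50 mM | 0.650 mM | 20 °C | everything together at the start | 15 min |

- epsilon (time / min: side product / %, target / %, substrate / %): 0.833: 5, 66, 28; 2.50: 6, 84, 6; 4.00: 7, 90, 4; 6.00: 10, 92, 0; 10.0: 7, 91, 0
- eta (time / min: side product / %, target / %, substrate / %): 1.00: 2, 59, 42; 3.00: 0, 65, 35; 6.00: 1, 64, 36; 8.00: 0, 62, 39; 12.0: 1, 62, 32
- delta (time / min: side product / %, target / %, substrate / %): 1.00: 20, 79, 3; 3.00: 16, 86, 0; 6.00: 17, 84, 0; 8.00: 17, 84, 0; 12.0: 16, 82, 1

(each reading ± 1.5 percentage points)

1. the flask with the highest amount of side product, in percent of the substrate charged ("all alike" if they lie within 1.5 percentage points) (spring / winter / summer / dusk / autumn / all alike)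
2. final side product, as a percentage of the substrate charged, in spring
3. final side product, as a percentage of the substrate charged, in winter
4. final side product, as a percentage of the substrate charged, in summer
5. final side product, as a percentage of the substrate charged, in dusk
6. final side product, as a percentage of the substrate charged, in autumn

- what is said of target includes crystals
- crystals is a solid; its amount is given per volume of the solution
- steps that have been proposed: substrate + coupling partner -> target; substrate + 2 coupling partner -> side product; crystals <-> target

Taking the proposed steps as written, target takes one coupling partner per substrate and side product takes two, so I let target form in proportion to substrate times partner, and side product in proportion to substrate times partner squared. Substrate cancels in the quotient, which leaves side product made per target made, at a fixed temperature, equal to a number times the partner standing at that moment.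

Side product is the small thing here, so I reckoned it as a correction. In the delta run the late readings averaged 16.7% side product and 83.3% target. Taking the partner to fall evenly with conversion, I put its average along the way midway between start and end, at 1.01 mM. That gave a reading of 0.198 mM⁻¹ at 15 °C for the selectivity factor, the side product made per target made and per mM of partner standing.

In the eta run, at 26 °C, the partner was the limiting reagent, 0.33 mM against 0.50 mM of substrate. Side product averaged 0.800% on 62.4% target, which reads as 0.0777 mM⁻¹, a weak reading with each point good to 1.5 percentage points. Warmth seemed to lower the factor.

Autumn, at 20 °C, lies between those temperatures. With the substrate taken to target, its partner averages 0.400 mM, so I expected side product between 3.11% and 7.92% of target. I expected less in spring and winter, where the partner arrives over 6.0 min, and most in summer and dusk, which start at −10 °C. No earlier run reaches that cold, so I gave those two no number.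

The forecast named summer, with 28% there, 26% in dusk, 5% in autumn, 2.8% in winter and 1.8% in spring, holding for summer that “most reaction occurs cold at high partner concentration”.

The flask with the most side product was summer, at 17.1%, followed by dusk at 14.9%, autumn at 6.16%, winter at 3.12% and spring at 1.34%. Over the first 6.0 min the partner averaged 0.0771 mM in spring, against 0.167 mM in autumn. My factor, read at 15 °C although spring stood at 20 °C, with spring's mean partner over those minutes taken as the average along the way and its 98.7% of target, gives 1.51% side product for spring.

    substrate + coupling partner → target (k = 92.0 M⁻¹ s⁻¹, Ea = 50.0 kJ mol⁻¹)
    substrate + 2 coupling partner → side product (k = 16000 M⁻² s⁻¹, Ea = 20.0 kJ mol⁻¹)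
    crystals ⇌ target, rate k3*(cs3 - [target]) while solid is left; crystals form when [target] > cs3 (solubility = 0.330 mM, k = 2.50 s⁻¹)
    (constants at 20 °C)

In the neighbour flask, spring with 0.16 mM of partner, I took the fed partner to stand near feed rate over the target step's rate constant times mean substrate, with that mean midway between charge and end, which is about 0.0115 mM, so the same factor, still the reading at 15 °C, and 31.9% of target give 0.0726% side product. The computed flask holds 0.0580%.

The runs come from a simulation for substances that don't exist; scatter was added.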